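**Retrosynthetic overview**
1. The target comes from a Δ4-3-ketone by Luche reduction and 3β-propionylation. The α-(methoxycarbonyl)vinyl group comes from a C7 malonate by decarboxylative Mannich methylenation, and the C8 acetate is carried from the acyclic stage.
2. Key disconnection: the bicyclic enone is cut to an acyclic 1,7-enyne acetate and a two-carbon silylated ynol ether. An enantioselective rhodium-catalysed [2+2+2] cycloaddition forms C1–C2, C3–C4 and C5–C10 in one operation; ring B closes first (metallacycle), ring A second (reductive elimination).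
3. Enabling feature: ring A is a cyclohexene whose tetrasubstituted C4=C5 bond is exocyclic to ring B and lies between quaternary C10 and oxygenated C3. C4=C5 is read as a former alkyne, C10–C1 as a former 1,1-disubstituted alkene and C2–C3(O) as a former ynol ether.
4. The enyne comes from hex-4-ynal by organo-photoredox α-malonylation (sets C7) and Felkin-matched asymmetric methallylboration (sets C8). C10 then comes from the chiral rhodium catalyst and C3 from C10.

Key step: step 7

Remark: the target is read as the 3S,7R,8R,10R isomer (3β-propionyloxy, 8β-acetoxy, 7β side chain, 10β-methyl); eudesmane locants C1–C15 are used for the corresponding atoms of all intermediates, and compounds 1, 3, 6 and 10 (the last as its hexane solution) are taken as commercial.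

**Route**

Step 1
Reactants: 1 di-tert-butyl malonate
Product: 2 di-tert-butyl 2-bromomalonate
Conditions: NBS, Mg(ClO4)2 (10 mol %), MeCN, rt
Reagents that add atoms: N-bromosuccinimide, O=C1CCC(=O)N1Br
Why: Lewis-acid-catalysed electrophilic α-bromination of a 1,3-dicarbonyl compound with NBS should stop at the monobromide under neutral conditions that spare the tert-butyl esters.

Step 2
Reactants: 3 hex-4-yn-1-ol
Product: 4 hex-4-ynal
Conditions: PhI(OAc)2, TEMPO (10 mol %), CH2Cl2, rt
Reagents that add atoms: none
Why: The oxoammonium-mediated TEMPO/PhI(OAc)2 oxidation takes a primary alcohol to the aldehyde without over-oxidation and leaves the internal alkyne untouched.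

Step 3
Reactants: 4 hex-4-ynal; 2 di-tert-butyl 2-bromomalonate
Product: 5 di-tert-butyl 2-[(2R)-1-oxohex-4-yn-2-yl]malonate
Conditions: Ru(bpy)3Cl2 (0.5 mol %), (2R,5S)-2-tert-butyl-3,5-dimethylimidazolidin-4-one·TfOH (20 mol %; the antipode that leads to the 2R aldehyde), 2,6-lutidine, DMF, blue LEDs, rt
Reagents that add atoms: none
Why: In this organo-photoredox α-alkylation of an aldehyde the electrophilic malonyl radical formed by reduction of 2 adds to the open face of the chiral enamine, so C7 (R) is set by the imidazolidinone, and the internal alkyne is a much poorer acceptor for this radical than the enamine.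

Step 4
Reactants: 5 di-tert-butyl 2-[(2R)-1-oxohex-4-yn-2-yl]malonate; 6 2-methylallylboronic acid pinacol ester
Product: 8 di-tert-butyl 2-[(4R,5R)-4-hydroxy-2-methylnon-1-en-7-yn-5-yl]malonate, via borate ester 7 (not isolated)
Conditions: (R)-TRIP phosphoric acid (5 mol %; the antipode chosen to direct allyl transfer to the Re face), toluene, −30 °C; aqueous work-up
Reagents that add atoms: none
Why: Chiral-phosphoric-acid-catalysed allylboration through a closed chair transition state should deliver the methallyl group to the Re face, which is also the Felkin–Anh face of the α-branched aldehyde (malonyl group as the large substituent), so C8 (R) is set anti to C7 under matched control and the near-neutral conditions avoid epimerization at C7.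

Step 5
Reactants: 8 di-tert-butyl 2-[(4R,5R)-4-hydroxy-2-methylnon-1-en-7-yn-5-yl]malonate
Product: 9 di-tert-butyl 2-[(4R,5R)-4-acetoxy-2-methylnon-1-en-7-yn-5-yl]malonate
Conditions: Ac2O, pyridine, DMAP (5 mol %), CH2Cl2, 0 °C to rt
Reagents that add atoms: acetic anhydride, CC(=O)OC(C)=O
Why: DMAP-catalysed acylation of the secondary alcohol installs the C8 acetate of the target early, and the bulky tert-butyl esters resist the competing γ-lactonization.

Step 6
Reactants: 10 ethoxyacetylene
Product: 12 (ethoxyethynyl)trimethylsilane, via lithium ethoxyacetylide 11 (not isolated)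
Conditions: n-BuLi, THF, −78 °C; Me3SiCl, −78 °C to rt
Reagents that add atoms: chlorotrimethylsilane, C[Si](C)(C)Cl
Why: Deprotonation of the terminal alkyne and C-silylation of the lithium acetylide is a standard alkynylsilane synthesis and gives a capped ynol ether that cannot self-trimerize.

Step 7
Reactants: 9 di-tert-butyl 2-[(4R,5R)-4-acetoxy-2-methylnon-1-en-7-yn-5-yl]malonate; 12 (ethoxyethynyl)trimethylsilane
Product: 15 di-tert-butyl 2-(8β-acetoxy-4,10β-dimethyl-3-oxo-Δ4-octalin-7β-yl)malonate, via silyl dienol ether cycloadduct 13 (not isolated), via desilylated dienol ether 14 (not isolated)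
Conditions: [Rh(cod)2]BF4 (10 mol %), (S)-Tol-BINAP (10 mol %; provisional antipode, to be matched against (R) in the first run), ClCH2CH2Cl, 60 °C, 12 added slowly; then 1 M HCl, THF, rt
Reagents that add atoms: water, O
Why: Proposed new method: cationic monovalent rhodium should couple the butynyl alkyne and the 1,1-disubstituted alkene of 9 oxidatively to a rhodacyclopentene (C5–C10 bond; ring B closed as a six-membered ring by oxidative cyclization), alkyne 12 should then insert into the Rh–C4 bond (C3–C4) and C(sp3)–C(sp2) reductive elimination from the seven-membered rhodacycle should form C1–C2 and close ring A, the closest known reaction type being the [Rh(cod)2]BF4/Tol-BINAP-catalysed enantioselective [2+2+2] cycloaddition of 1,6-enynes bearing 1,1-disubstituted alkenes with alkynes, extended here to a 1,7-enyne and to a silylated ynol ether. The one new stereocentre, quaternary C10, is set in the oxidative cyclization by the chiral bisphosphine through its choice of alkene face; the metallacycle forces C1 equatorial and the methyl group axial on ring B, and the substrate bias is small (equatorial malonyl group at C7 in favour, syn-axial C8 acetate against), so catalyst control has to decide. The step needs regioselectivity for the orientation of 12, which should follow from the polarization of the ynol ether (vinyl carbon C4 migrates to the electrophilic oxygen-bearing carbon, rhodium goes to the silicon-bearing carbon) and from the bulk of the silyl group, which avoids the methyl-bearing C4. It also needs chemoselectivity for cross-cycloaddition, which the silyl-capped internal alkyne and the two tether substituents of 9 (easier six-membered closure) are meant to secure. Aqueous acid then protonates C2 of diene 13, silicon is lost to give 14, and hydrolysis of this enol ether gives the conjugated enone 15 while the tert-butyl esters and the acetate survive.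

Step 8
Reactants: 15 di-tert-butyl 2-(8β-acetoxy-4,10β-dimethyl-3-oxo-Δ4-octalin-7β-yl)malonate
Product: 16 2-(8β-acetoxy-4,10β-dimethyl-3-oxo-Δ4-octalin-7β-yl)malonic acid
Conditions: CF3CO2H/CH2Cl2 (1:3), 0 °C to rt
Reagents that add atoms: none
Why: Acidolysis of the tert-butyl esters by loss of isobutene leaves the acetate, the enone and the tetrasubstituted alkene unchanged and gives the malonic acid needed for methylenation.

Step 9
Reactants: 16 2-(8β-acetoxy-4,10β-dimethyl-3-oxo-Δ4-octalin-7β-yl)malonic acid
Product: 18 8β-acetoxy-3-oxoeudesma-4,11(13)-dien-12-oic acid, via Mannich base 17 (not isolated)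
Conditions: (CH2O)n, Et2NH, EtOAc, rt then 75 °C
Reagents that add atoms: formaldehyde (as paraformaldehyde), C=O
Why: Mannich reaction of the malonic acid with the iminium ion from formaldehyde and diethylamine, followed by decarboxylative elimination of the amine (decarboxylative Mannich methylenation), should give the 2-substituted acrylic acid without enolizing the enone or touching C7.

Step 10
Reactants: 18 8β-acetoxy-3-oxoeudesma-4,11(13)-dien-12-oic acid
Product: 20 methyl 8β-acetoxy-3-oxoeudesma-4,11(13)-dien-12-oate, via potassium carboxylate 19 (not isolated)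
Conditions: MeI, KHCO3, DMF, rt
Reagents that add atoms: iodomethane, CI
Why: SN2 O-alkylation of the carboxylate with iodomethane proceeds under hydrogencarbonate conditions that are too weak to enolize the ketone or cleave the acetate.

Step 11
Reactants: 20 methyl 8β-acetoxy-3-oxoeudesma-4,11(13)-dien-12-oate
Product: 21 methyl 8β-acetoxy-3β-hydroxyeudesma-4,11(13)-dien-12-oate
Conditions: NaBH4, CeCl3·7H2O, MeOH, −78 to −40 °C
Reagents that add atoms: none
Why: Luche reduction should reduce only the ring enone in the 1,2 sense (acrylate and esters are inert at low temperature), with hydride arriving axially on the α face opposite the axial 10β-methyl group, so the pseudo-equatorial 3β-alcohol (3S) forms under substrate control.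

Step 12
Reactants: 21 methyl 8β-acetoxy-3β-hydroxyeudesma-4,11(13)-dien-12-oate
Product: 22 methyl 8β-acetoxy-3β-propionyloxyeudesma-4,11(13)-dien-12-oate (CNP0198123.1)
Conditions: (EtCO)2O, Et3N, DMAP (10 mol %), CH2Cl2, 0 °C to rt
Reagents that add atoms: propionic anhydride, CCC(=O)OC(=O)CC
Why: DMAP-catalysed esterification of the unhindered allylic alcohol proceeds with retention at C3 and completes the target.

**Compound list**
1 | di-tert-butyl malonate | CC(C)(C)OC(=O)CC(=O)OC(C)(C)C | starting material
2 | di-tert-butyl 2-bromomalonate | CC(C)(C)OC(=O)C(Br)C(=O)OC(C)(C)C | intermediate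
3 | hex-4-yn-1-ol | CC#CCCCO | starting material
4 | hex-4-ynal | CC#CCCC=O | intermediate
5 | di-tert-butyl 2-[(2R)-1-oxohex-4-yn-2-yl]malonate | O=C[C@H](CC#CC)C(C(=O)OC(C)(C)C)C(=O)OC(C)(C)C | intermediate
6 | 2-methylallylboronic acid pinacol ester | C=C(C)CB1OC(C)(C)C(C)(C)O1 | starting material
7 | pinacol borate ester of alcohol 8 (4R,5R; O–B bond at C4 of the chain) | C=C(C)C[C@@H](OB1OC(C)(C)C(C)(C)O1)[C@H](CC#CC)C(C(=O)OC(C)(C)C)C(=O)OC(C)(C)C | intermediate
8 | di-tert-butyl 2-[(4R,5R)-4-hydroxy-2-methylnon-1-en-7-yn-5-yl]malonate | C=C(C)C[C@@H](O)[C@H](CC#CC)C(C(=O)OC(C)(C)C)C(=O)OC(C)(C)C | intermediate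
9 | di-tert-butyl 2-[(4R,5R)-4-acetoxy-2-methylnon-1-en-7-yn-5-yl]malonate | C=C(C)C[C@@H](OC(C)=O)[C@H](CC#CC)C(C(=O)OC(C)(C)C)C(=O)OC(C)(C)C | intermediate
10 | ethoxyacetylene | C#COCC | starting material
11 | lithium ethoxyacetylide | [Li]C#COCC | intermediate
12 | (ethoxyethynyl)trimethylsilane | CCOC#C[Si](C)(C)C | intermediate
13 | bicyclic 3-ethoxy-2-(trimethylsilyl)-2,4-diene: ring A with C2=C3 and C4=C5, 4-methyl, 10β-methyl, 8β-acetoxy, 7β-CH(CO2t-Bu)2 | CC(C)(C)OC(=O)C(C(=O)OC(C)(C)C)[C@H]1CC2=C(C)C(OCC)=C([Si](C)(C)C)C[C@]2(C)C[C@H]1OC(C)=O | intermediate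
14 | bicyclic 3-ethoxy-2,4-diene: as 13 with H in place of the silyl group | CC(C)(C)OC(=O)C(C(=O)OC(C)(C)C)[C@H]1CC2=C(C)C(OCC)=CC[C@]2(C)C[C@H]1OC(C)=O | intermediate
15 | di-tert-butyl 2-(8β-acetoxy-4,10β-dimethyl-3-oxo-Δ4-octalin-7β-yl)malonate (7R,8R,10R) | CC(C)(C)OC(=O)C(C(=O)OC(C)(C)C)[C@H]1CC2=C(C)C(=O)CC[C@]2(C)C[C@H]1OC(C)=O | intermediate
16 | 2-(8β-acetoxy-4,10β-dimethyl-3-oxo-Δ4-octalin-7β-yl)malonic acid | OC(=O)C(C(=O)O)[C@H]1CC2=C(C)C(=O)CC[C@]2(C)C[C@H]1OC(C)=O | intermediate
17 | 2-[(diethylamino)methyl] derivative of malonic acid 16 (Mannich base) | CCN(CC)CC(C(=O)O)(C(=O)O)[C@H]1CC2=C(C)C(=O)CC[C@]2(C)C[C@H]1OC(C)=O | intermediate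
18 | 8β-acetoxy-3-oxoeudesma-4,11(13)-dien-12-oic acid | C=C(C(=O)O)[C@H]1CC2=C(C)C(=O)CC[C@]2(C)C[C@H]1OC(C)=O | intermediate
19 | potassium 8β-acetoxy-3-oxoeudesma-4,11(13)-dien-12-oate | C=C(C(=O)[O-])[C@H]1CC2=C(C)C(=O)CC[C@]2(C)C[C@H]1OC(C)=O.[K+] | intermediate
20 | methyl 8β-acetoxy-3-oxoeudesma-4,11(13)-dien-12-oate | C=C(C(=O)OC)[C@H]1CC2=C(C)C(=O)CC[C@]2(C)C[C@H]1OC(C)=O | intermediate
21 | methyl 8β-acetoxy-3β-hydroxyeudesma-4,11(13)-dien-12-oate | C=C(C(=O)OC)[C@H]1CC2=C(C)[C@@H](O)CC[C@]2(C)C[C@H]1OC(C)=O | intermediate
22 | methyl 8β-acetoxy-3β-propionyloxyeudesma-4,11(13)-dien-12-oate (3S,7R,8R,10R) | C=C(C(=O)OC)[C@H]1CC2=C(C)[C@@H](OC(=O)CC)CC[C@]2(C)C[C@H]1OC(C)=O | target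

**Step count and risks**

Total step count: 12 (steps 1 and 6 prepare the partners 2 and 12). Longest linear sequence: 10 steps (3 → 4 → 5 → 8 → 9 → 15 → 16 → 18 → 20 → 21 → 22).

Steps most likely to fail:

1. Step 7 (proposed new method). The six-membered oxidative cyclization of the 1,7-enyne may be slow enough for the ynol ether to be consumed unproductively. The ynol ether may insert in the reverse orientation. Ligand and substrate may be mismatched, eroding facial selectivity at C10. Fallback, setting out from 9 and using known reaction types: acetylene (1 atm), the established alkyne partner for quaternary-centre-forming enyne [2+2+2] cycloadditions, is used with the same kind of [Rh(cod)2]BF4/Tol-BINAP catalyst and should give the homoannular diene F1 with no regiochemical question. Mukaiyama hydration (Mn(dpm)3, PhSiH3, O2, i-PrOH, then PPh3) should place hydrogen on C2 and oxygen on C3 through the C3–C4–C5 allyl radical, giving the allylic alcohol F2 as a mixture of C3 epimers. Dess–Martin oxidation returns to the route at 15.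

2. Step 4. Facial selectivity in the carbonyl addition may be poor if the catalyst preference and the Felkin–Anh preference do not reinforce each other, and C7 may epimerize by enolization of the α-branched aldehyde. Fallback, setting out from 5, which sets C8 by SN2 inversion instead of by a facial choice: an indium-mediated Barbier addition of methallyl bromide (THF/water) needs no stereocontrol and gives 8 together with the (4S,5R) alcohol F3. Dess–Martin oxidation of the mixture gives the ketone F4. LiBH(s-Bu)3 at −78 °C should reduce F4 under Felkin–Anh control to F3 alone. Mitsunobu inversion with acetic acid (PPh3, DIAD) should give the acetate directly, so the fallback returns to the route at 9 and step 5 is not needed.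

3. Step 9. Aminomethylation of the enone may compete, diethylamine may add to the new acrylic acid, and the decarboxylative elimination may be incomplete. Fallback, setting out from 15, which installs the methylene carbon on the malonate ester before the acids are freed: C-alkylation of the malonate anion (NaH, THF, 0 °C) with N,N-dimethylmethyleneiminium iodide (Eschenmoser's salt) should give the Mannich base F5. CF3CO2H cleaves the tert-butyl esters to the amino diacid F6. Heating with NaOAc in dioxane should bring about decarboxylative loss of dimethylamine, returning to the route at 18 (steps 8 and 9 are replaced).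

**Further compounds**
F1 | step 7 | di-tert-butyl 2-(8β-acetoxy-4,10β-dimethyl-Δ2,Δ4-hexalin-7β-yl)malonate (homoannular 2,4-diene) | CC(C)(C)OC(=O)C(C(=O)OC(C)(C)C)[C@H]1CC2=C(C)C=CC[C@]2(C)C[C@H]1OC(C)=O
F2 | step 7 | di-tert-butyl 2-(8β-acetoxy-3-hydroxy-4,10β-dimethyl-Δ4-octalin-7β-yl)malonate (C3 epimers) | CC(C)(C)OC(=O)C(C(=O)OC(C)(C)C)[C@H]1CC2=C(C)C(O)CC[C@]2(C)C[C@H]1OC(C)=O
F3 | step 4 | di-tert-butyl 2-[(4S,5R)-4-hydroxy-2-methylnon-1-en-7-yn-5-yl]malonate | C=C(C)C[C@H](O)[C@H](CC#CC)C(C(=O)OC(C)(C)C)C(=O)OC(C)(C)C
F4 | step 4 | di-tert-butyl 2-[(5R)-2-methyl-4-oxonon-1-en-7-yn-5-yl]malonate | C=C(C)CC(=O)[C@H](CC#CC)C(C(=O)OC(C)(C)C)C(=O)OC(C)(C)C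
F5 | step 9 | di-tert-butyl 2-(8β-acetoxy-4,10β-dimethyl-3-oxo-Δ4-octalin-7β-yl)-2-[(dimethylamino)methyl]malonate | CN(C)CC(C(=O)OC(C)(C)C)(C(=O)OC(C)(C)C)[C@H]1CC2=C(C)C(=O)CC[C@]2(C)C[C@H]1OC(C)=O
F6 | step 9 | 2-(8β-acetoxy-4,10β-dimethyl-3-oxo-Δ4-octalin-7β-yl)-2-[(dimethylamino)methyl]malonic acid | CN(C)CC(C(=O)O)(C(=O)O)[C@H]1CC2=C(C)C(=O)CC[C@]2(C)C[C@H]1OC(C)=O
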